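**Retrosynthetic overview**
1. The target is reached by cleaving all fifteen methyl ethers of tetraphenol 21. Its four ring D hydroxyls come from the formyl groups of tetra-aldehyde 19 by Baeyer–Villiger (Dakin-type) oxidation.
2. Key disconnection: the two ether bonds between the ring C C4 oxygens and ring D C1. The strategy rests on ring D C1, which carries the ether oxygen from ring C and is flanked by hydroxyls at C2 and C6. Two formyl groups at those positions activate a fluoride on C1 for SNAr and are afterwards oxidised to the hydroxyls.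
3. Core bis-phenol 11 (rings A, B, C, C): ring B from 2,6-difluoro-4-methoxybenzaldehyde by two-fold SNAr with phenol 4, Dakin oxidation, copper-catalysed O-arylation with the ring A iodide, then debenzylation.
4. Fluorodialdehyde 18 (rings D–E): 4-bromo-2-fluoro-5-methoxybenzaldehyde, acetal, lithiation and formylation between F and Br, Suzuki–Miyaura coupling with the ring E boronic acid.
5. No ring is formed in the route; the seven benzene rings are bought and joined in the order C to B, then A, then D–E onto C.

Key step: step 10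

Assumption: the target has no stereogenic element (ring E is symmetric, so the D–E axes are not stereogenic), and 4-bromo-2-fluoro-5-methoxybenzaldehyde is taken as purchased because bromination of 2-fluoro-5-methoxybenzaldehyde is not reliably selective for C4.

**Route**

Step 1
Reactants: 1 4-hydroxy-2,6-dimethoxybenzaldehyde
Product: 2 4-(benzyloxy)-2,6-dimethoxybenzaldehyde
Conditions: BnBr, K2CO3, DMF, rt
Reagents that add atoms: benzyl bromide, BrCc1ccccc1
Why: Williamson etherification of the only phenol, which is acidified by the para formyl group, so O-benzylation under carbonate base is straightforward.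

Step 2
Reactants: 2 4-(benzyloxy)-2,6-dimethoxybenzaldehyde
Product: 4 4-(benzyloxy)-2,6-dimethoxyphenol, via aryl formate 3 (not isolated)
Conditions: mCPBA, CH2Cl2, 0 °C to rt; then K2CO3 (cat.), MeOH, rt
Reagents that add atoms: 3-chloroperoxybenzoic acid (mCPBA), OOC(=O)c1cccc(Cl)c1
Why: Baeyer–Villiger (Dakin-type) oxidation in which the 2,4,6-trioxygenated aryl group migrates in preference to hydride, followed by base-catalysed methanolysis of the formate, which places the free hydroxyl between the two methoxy groups and the benzyl ether para to it without any regiochemical ambiguity.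

Step 3
Reactants: 5 2,6-difluoro-4-methoxybenzaldehyde; 4 4-(benzyloxy)-2,6-dimethoxyphenol (two equivalents enter)
Product: 6 2,6-bis[4-(benzyloxy)-2,6-dimethoxyphenoxy]-4-methoxybenzaldehyde
Conditions: Cs2CO3, DMSO, 110 °C, under N2
Reagents that add atoms: none
Why: Two-fold SNAr in which each fluoride is ortho to the formyl group that stabilises the Meisenheimer anion and has only a hydrogen on its other side, so the hindered cesium phenoxide of 4 can displace both fluorides in polar aprotic solvent.

Step 4
Reactants: 6 2,6-bis[4-(benzyloxy)-2,6-dimethoxyphenoxy]-4-methoxybenzaldehyde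
Product: 8 2,6-bis[4-(benzyloxy)-2,6-dimethoxyphenoxy]-4-methoxyphenol, via ring B formate 7 (not isolated)
Conditions: mCPBA, CH2Cl2, 0 °C to rt; then K2CO3 (cat.), MeOH, rt
Reagents that add atoms: 3-chloroperoxybenzoic acid (mCPBA), OOC(=O)c1cccc(Cl)c1
Why: Baeyer–Villiger (Dakin-type) oxidation favoured by the para methoxy and two ortho aryloxy donors on ring B and by the out-of-plane formyl group, so aryl migration gives the formate and methanolysis gives the ring B C2 phenol.

Step 5
Reactants: 8 2,6-bis[4-(benzyloxy)-2,6-dimethoxyphenoxy]-4-methoxyphenol; 9 1-iodo-3,5-dimethoxybenzene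
Product: 10 1,3-bis[4-(benzyloxy)-2,6-dimethoxyphenoxy]-2-(3,5-dimethoxyphenoxy)-5-methoxybenzene
Conditions: CuI (cat.), picolinic acid (cat.), K3PO4, DMSO, 90 °C
Reagents that add atoms: none
Why: Ullmann-type O-arylation catalysed by monovalent copper with the picolinic acid ligand system that tolerates di-ortho-substituted phenols, using an aryl iodide with no ortho substituent so that all the crowding sits on the phenoxide, while benzyl and methyl ethers are inert.

Step 6
Reactants: 10 1,3-bis[4-(benzyloxy)-2,6-dimethoxyphenoxy]-2-(3,5-dimethoxyphenoxy)-5-methoxybenzene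
Product: 11 4,4'-{[2-(3,5-dimethoxyphenoxy)-5-methoxy-1,3-phenylene]bis(oxy)}bis(3,5-dimethoxyphenol) (core bis-phenol)
Conditions: H2 (1 atm), 10% Pd/C, EtOAc/MeOH, rt
Reagents that add atoms: none
Why: Catalytic hydrogenolysis removes only the two benzyl ethers, since methyl and diaryl ethers do not react, and so frees exactly the two ring C C4 hydroxyls.

Step 7
Reactants: 12 4-bromo-2-fluoro-5-methoxybenzaldehyde
Product: 13 2-(4-bromo-2-fluoro-5-methoxyphenyl)-1,3-dioxolane
Conditions: HOCH2CH2OH, p-TsOH·H2O (cat.), toluene, reflux, Dean–Stark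
Reagents that add atoms: ethylene glycol, OCCO
Why: Acid-catalysed acetalisation with azeotropic removal of water masks the aldehyde as a dioxolane that is stable to lithium amide base.

Step 8
Reactants: 13 2-(4-bromo-2-fluoro-5-methoxyphenyl)-1,3-dioxolane
Product: 15 6-bromo-3-(1,3-dioxolan-2-yl)-2-fluoro-5-methoxybenzaldehyde, via aryllithium 14 (not isolated)
Conditions: LiN(i-Pr)2, THF, −78 °C; DMF, −78 °C; aq. NH4Cl
Reagents that add atoms: N,N-dimethylformamide, CN(C)C=O
Why: Directed ortho-metalation at the one hydrogen flanked by fluorine and bromine, by far the most acidic site, with an amide base that does not undergo bromine–lithium exchange, followed by formylation with DMF at low temperature before lithium halide can be eliminated.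

Step 9
Reactants: 15 6-bromo-3-(1,3-dioxolan-2-yl)-2-fluoro-5-methoxybenzaldehyde; 16 (2,4,6-trimethoxyphenyl)boronic acid
Product: 18 2-fluoro-5-methoxy-4-(2,4,6-trimethoxyphenyl)isophthalaldehyde, via biaryl monoacetal 17 (not isolated)
Conditions: Pd2(dba)3 (cat.), SPhos, K3PO4, toluene/H2O, 100 °C; then 2 M HCl, THF, rt
Reagents that add atoms: water, O
Why: Suzuki–Miyaura coupling with zerovalent palladium and the bulky dialkylbiarylphosphine SPhos, which supports tetra-ortho-substituted biaryl formation, run while one formyl group is still an acetal so that the fluoride is only singly activated toward the base, after which acid hydrolysis unveils the second aldehyde.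

Step 10
Reactants: 11 core bis-phenol; 18 2-fluoro-5-methoxy-4-(2,4,6-trimethoxyphenyl)isophthalaldehyde (two equivalents enter)
Product: 19 heptamer tetra-aldehyde (11 with a 2,6-diformyl-4-methoxy-3-(2,4,6-trimethoxyphenyl)phenyl group on each ring C C4 oxygen)
Conditions: K2CO3, DMF, rt to 50 °C
Reagents that add atoms: none
Why: Each ring C phenoxide of 11 adds to the fluorine-bearing carbon of 18 to give a Meisenheimer anion whose charge is delocalised into both ortho formyl groups, and loss of fluoride then forms the bond from oxygen to ring D C1, once on each arm. The closest known reaction type is SNAr of phenoxides on ortho-formyl fluoroarenes, here with double ortho activation so that a mild temperature should suffice. No ring is closed and no stereocentre is created. The step needs site selectivity on both partners: 11 has only the two ring C C4 hydroxyls free, each with hydrogens beside it, and 18 has a single leaving group, so the crowding is confined to the activated electrophile where SNAr tolerates it. The formyl groups that drive the substitution end up at C2 and C6 of ring D, where the target has hydroxyls, so no activating group has to be removed.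

Step 11
Reactants: 19 heptamer tetra-aldehyde
Product: 21 heptamer tetraphenol (hydroxyls at C2 and C6 of each ring D, all other oxygens methylated), via tetraformate 20 (not isolated)
Conditions: mCPBA (excess), CH2Cl2, 0 °C to rt; then K2CO3 (cat.), MeOH, rt
Reagents that add atoms: 3-chloroperoxybenzoic acid (mCPBA), OOC(=O)c1cccc(Cl)c1
Why: Four-fold Baeyer–Villiger (Dakin-type) oxidation in which each formyl group has the aryloxy oxygen ortho to it to assist aryl migration, followed by methanolysis of the four formates, as is established for ortho-aryloxybenzaldehydes made by SNAr.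

Step 12
Reactants: 21 heptamer tetraphenol
Product: 22 CNP0227063.0 (target, all nineteen hydroxyls free)
Conditions: BBr3 (excess), CH2Cl2, −78 °C to rt; then MeOH, H2O
Reagents that add atoms: none
Why: Lewis-acid cleavage of the fifteen aryl methyl ethers by BBr3 through bromide attack on the O-methyl carbon of the boron-complexed ether, conditions under which diaryl ether and biaryl bonds are not broken.

**Compound list**
1 | 4-hydroxy-2,6-dimethoxybenzaldehyde | COc1cc(O)cc(OC)c1C=O | starting material
2 | 4-(benzyloxy)-2,6-dimethoxybenzaldehyde | COc1cc(OCc2ccccc2)cc(OC)c1C=O | intermediate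
3 | 4-(benzyloxy)-2,6-dimethoxyphenyl formate | COc1cc(OCc2ccccc2)cc(OC)c1OC=O | intermediate
4 | 4-(benzyloxy)-2,6-dimethoxyphenol | COc1cc(OCc2ccccc2)cc(OC)c1O | intermediate
5 | 2,6-difluoro-4-methoxybenzaldehyde | COc1cc(F)c(C=O)c(F)c1 | starting material
6 | 2,6-bis[4-(benzyloxy)-2,6-dimethoxyphenoxy]-4-methoxybenzaldehyde | COc1cc(Oc2c(OC)cc(OCc3ccccc3)cc2OC)c(C=O)c(Oc2c(OC)cc(OCc3ccccc3)cc2OC)c1 | intermediate
7 | 2,6-bis[4-(benzyloxy)-2,6-dimethoxyphenoxy]-4-methoxyphenyl formate | COc1cc(Oc2c(OC)cc(OCc3ccccc3)cc2OC)c(OC=O)c(Oc2c(OC)cc(OCc3ccccc3)cc2OC)c1 | intermediate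
8 | 2,6-bis[4-(benzyloxy)-2,6-dimethoxyphenoxy]-4-methoxyphenol | COc1cc(Oc2c(OC)cc(OCc3ccccc3)cc2OC)c(O)c(Oc2c(OC)cc(OCc3ccccc3)cc2OC)c1 | intermediate
9 | 1-iodo-3,5-dimethoxybenzene | COc1cc(I)cc(OC)c1 | starting material
10 | 1,3-bis[4-(benzyloxy)-2,6-dimethoxyphenoxy]-2-(3,5-dimethoxyphenoxy)-5-methoxybenzene | COc1cc(OC)cc(Oc2c(Oc3c(OC)cc(OCc4ccccc4)cc3OC)cc(OC)cc2Oc2c(OC)cc(OCc3ccccc3)cc2OC)c1 | intermediate
11 | 4,4'-{[2-(3,5-dimethoxyphenoxy)-5-methoxy-1,3-phenylene]bis(oxy)}bis(3,5-dimethoxyphenol) | COc1cc(OC)cc(Oc2c(Oc3c(OC)cc(O)cc3OC)cc(OC)cc2Oc2c(OC)cc(O)cc2OC)c1 | intermediate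
12 | 4-bromo-2-fluoro-5-methoxybenzaldehyde | COc1cc(C=O)c(F)cc1Br | starting material
13 | 2-(4-bromo-2-fluoro-5-methoxyphenyl)-1,3-dioxolane | COc1cc(C2OCCO2)c(F)cc1Br | intermediate
14 | [6-bromo-3-(1,3-dioxolan-2-yl)-2-fluoro-5-methoxyphenyl]lithium | COc1cc(C2OCCO2)c(F)c([Li])c1Br | intermediate
15 | 6-bromo-3-(1,3-dioxolan-2-yl)-2-fluoro-5-methoxybenzaldehyde | COc1cc(C2OCCO2)c(F)c(C=O)c1Br | intermediate
16 | (2,4,6-trimethoxyphenyl)boronic acid | COc1cc(OC)c(B(O)O)c(OC)c1 | starting material
17 | 3-(1,3-dioxolan-2-yl)-2-fluoro-5-methoxy-6-(2,4,6-trimethoxyphenyl)benzaldehyde | COc1cc(C2OCCO2)c(F)c(C=O)c1-c1c(OC)cc(OC)cc1OC | intermediate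
18 | 2-fluoro-5-methoxy-4-(2,4,6-trimethoxyphenyl)isophthalaldehyde | COc1cc(C=O)c(F)c(C=O)c1-c1c(OC)cc(OC)cc1OC | intermediate
19 | heptamer tetra-aldehyde, formyl groups at C2 and C6 of each ring D | COc1cc(OC)cc(Oc2c(Oc3c(OC)cc(Oc4c(C=O)cc(OC)c(-c5c(OC)cc(OC)cc5OC)c4C=O)cc3OC)cc(OC)cc2Oc2c(OC)cc(Oc3c(C=O)cc(OC)c(-c4c(OC)cc(OC)cc4OC)c3C=O)cc2OC)c1 | intermediate
20 | heptamer tetraformate, formyloxy groups at C2 and C6 of each ring D | COc1cc(OC)cc(Oc2c(Oc3c(OC)cc(Oc4c(OC=O)cc(OC)c(-c5c(OC)cc(OC)cc5OC)c4OC=O)cc3OC)cc(OC)cc2Oc2c(OC)cc(Oc3c(OC=O)cc(OC)c(-c4c(OC)cc(OC)cc4OC)c3OC=O)cc2OC)c1 | intermediate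
21 | heptamer tetraphenol, hydroxyls at C2 and C6 of each ring D, fifteen methyl ethers | COc1cc(OC)cc(Oc2c(Oc3c(OC)cc(Oc4c(O)cc(OC)c(-c5c(OC)cc(OC)cc5OC)c4O)cc3OC)cc(OC)cc2Oc2c(OC)cc(Oc3c(O)cc(OC)c(-c4c(OC)cc(OC)cc4OC)c3O)cc2OC)c1 | intermediate
22 | CNP0227063.0 | Oc1cc(O)cc(Oc2c(Oc3c(O)cc(Oc4c(O)cc(O)c(-c5c(O)cc(O)cc5O)c4O)cc3O)cc(O)cc2Oc2c(O)cc(Oc3c(O)cc(O)c(-c4c(O)cc(O)cc4O)c3O)cc2O)c1 | target

**Step count**
Total: 12 steps. Longest linear sequence: 9 steps (steps 1, 2, 3, 4, 5, 6, 10, 11, 12, from compound 1). The branch to 18 is 3 steps (steps 7, 8, 9).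

**Steps most likely to fail, with fallbacks**

Step 9. The coupling creates a biaryl with four ortho substituents, so transmetalation and reductive elimination may be slow. Protodeboronation of the electron-rich boronic acid and displacement of the activated fluoride by the aqueous base could then outrun C–C bond formation. The fallback is a base-free Negishi coupling that sets out from 15. 1,3,5-Trimethoxybenzene is lithiated with n-BuLi in THF at 0 °C to 2,4,6-trimethoxyphenyllithium F1, which is transmetalated with ZnCl2 to (2,4,6-trimethoxyphenyl)zinc chloride F2. F2 is coupled with 15 using Pd2(dba)3 and RuPhos in THF at 60 to 70 °C to give 17. Aqueous HCl in THF then hydrolyses the dioxolane and the route is rejoined at 18. Arylzinc halides do not add to aryl aldehydes under these conditions, and no hydroxide or boronic acid is present.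

Step 11. At each of the four formyl groups hydride migration may compete with aryl migration in the Criegee intermediate. The ring D ether oxygen is twisted out of conjugation by its two ortho substituents and the second formyl group is electron-withdrawing, so carboxylic acids could form at some sites. The fallback sets out from 19 and replaces the migrating hydrogen by methyl. MeMgBr in THF at 0 °C gives the tetrakis(1-hydroxyethyl) compound F3 as a mixture of diastereomers at the four carbinol carbons, which is of no consequence. Dess–Martin periodinane in CH2Cl2 oxidises it to the tetra(methyl ketone) F4. Baeyer–Villiger oxidation with mCPBA and CF3CO2H in CH2Cl2, where only aryl migration is available, gives the tetraacetate F5. Methanolysis with catalytic K2CO3 in MeOH rejoins the route at 21.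

Step 5. C–O bond formation at the copper-bound phenoxide, which is crowded by two 2,6-dimethoxyphenoxy groups, may be slow, so that hydrodeiodination of 9 and oxidative degradation of the electron-rich phenoxide take over. The fallback is a metal-free arylation that sets out from 8. Iodide 9 is oxidised with mCPBA and TsOH·H2O in MeCN and treated in the same flask with 1,3,5-trimethoxybenzene to give (3,5-dimethoxyphenyl)(2,4,6-trimethoxyphenyl)iodonium tosylate F6. Phenol 8 is deprotonated with KOt-Bu in THF and treated with F6 at rt to 40 °C. Ligand coupling at trivalent iodine should transfer the 3,5-dimethoxyphenyl group, the trimethoxyphenyl group staying on iodine, and this rejoins the route at 10.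

**Further compounds**
F1 | step 9 | 2,4,6-trimethoxyphenyllithium | COc1cc(OC)c([Li])c(OC)c1
F2 | step 9 | (2,4,6-trimethoxyphenyl)zinc chloride | COc1cc(OC)c([Zn]Cl)c(OC)c1
F3 | step 11 | heptamer with 1-hydroxyethyl groups at C2 and C6 of each ring D (diastereomer mixture) | COc1cc(OC)cc(Oc2c(Oc3c(OC)cc(Oc4c(C(C)O)cc(OC)c(-c5c(OC)cc(OC)cc5OC)c4C(C)O)cc3OC)cc(OC)cc2Oc2c(OC)cc(Oc3c(C(C)O)cc(OC)c(-c4c(OC)cc(OC)cc4OC)c3C(C)O)cc2OC)c1
F4 | step 11 | heptamer with acetyl groups at C2 and C6 of each ring D | COc1cc(OC)cc(Oc2c(Oc3c(OC)cc(Oc4c(C(C)=O)cc(OC)c(-c5c(OC)cc(OC)cc5OC)c4C(C)=O)cc3OC)cc(OC)cc2Oc2c(OC)cc(Oc3c(C(C)=O)cc(OC)c(-c4c(OC)cc(OC)cc4OC)c3C(C)=O)cc2OC)c1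
F5 | step 11 | heptamer with acetoxy groups at C2 and C6 of each ring D | COc1cc(OC)cc(Oc2c(Oc3c(OC)cc(Oc4c(OC(C)=O)cc(OC)c(-c5c(OC)cc(OC)cc5OC)c4OC(C)=O)cc3OC)cc(OC)cc2Oc2c(OC)cc(Oc3c(OC(C)=O)cc(OC)c(-c4c(OC)cc(OC)cc4OC)c3OC(C)=O)cc2OC)c1
F6 | step 5 | (3,5-dimethoxyphenyl)(2,4,6-trimethoxyphenyl)iodonium 4-methylbenzenesulfonate | COc1cc(OC)cc([I+]c2c(OC)cc(OC)cc2OC)c1.Cc1ccc(S(=O)(=O)[O-])cc1
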